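**Plan**

1. Labels (TBS = tert-butyldimethylsilyl): C1 (O–C= of the furanone), C2 (=CH), C3 (C=O), C4 (quaternary C–Me), C5=C6 (exocyclic enol-lactone alkene), C7=C11–C12(=O)–O–C6 (butenolide, C13 = CH2O on C11), C8 (CH–O), C9 (CH2), C10 (CH–Me).
2. Cuts, in retrosynthetic order: the C13 acetate and the C8 3-methylbut-2-enoate; C5=C6 (ring-closing vinylogous aldol of the butenolide onto a C5 aldehyde, then dehydration); the butenolide carbonyl C12=O (from a furan); then C1–C2 and C3–C4 together.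
3. Enabling feature: the furanone ring O–C1=C2–C3(=O)–C4 is a cycloisomerised 4-hydroxy-2-yn-1-one, so C2 and C3 are the two carbons of acetylene lying between a ketone-derived carbinol carbon (C4, the fully substituted centre) and an acyl carbon (C1). A ketone, acetylene and an N-methoxy-N-methylamide are therefore joined in one pot.
4. Forward order: east amide (C1, C7–C13, butenolide masked as a furan) and west ketone (C4, C5, C4-methyl) are made separately; three-component union; furanone ring by gold catalysis; furan to butenolide; C5 aldehyde; ten-membered ring by C5–C6 aldol and then C5=C6; the two esters last.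
5. Stereochemistry: C8 by catalyst control (iridium/chiral bisphosphine allylation–lactonisation); C10 by hydrogenation anti to the C8 substituent; C4 by chelation-controlled Grignard addition to a glycerate-derived ketone whose stereocentre is cut out afterwards; C5=C6 geometry by the bridged ring.

Key step: step 6

Remark: in step 3 the sense of induction is taken by analogy with the parent iridium-catalysed allylation of primary alcohols, and the ligand antipode would be used if a model alcohol showed the opposite sense.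

**Step 1**
Reactants: 1 methyl (4R)-2,2-dimethyl-1,3-dioxolane-4-carboxylate
Product: 3 1-[(4R)-2,2-dimethyl-1,3-dioxolan-4-yl]ethan-1-one, via Weinreb amide 2 (not isolated)
Conditions: MeNH(OMe)·HCl, i-PrMgCl, THF, −20 °C; then MeMgBr, −20 → 0 °C; aq. NH4Cl
Reagents that add atoms: methylmagnesium bromide, C[Mg]Br
Why: Acyl substitution of the ester by the magnesium amide gives the N-methoxy-N-methylamide, which takes up only one equivalent of MeMgBr (Weinreb ketone synthesis), so the methyl ketone should form without over-addition and without touching the α-alkoxy stereocentre.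

**Step 2**
Reactants: 4 furan-3,4-diyldimethanol
Product: 5 [4-(TBSOCH2)furan-3-yl]methanol
Conditions: NaH (1.0 equiv), THF, 0 °C → rt; t-BuMe2SiCl (1.0 equiv)
Reagents that add atoms: tert-butyl(chloro)dimethylsilane, CC(C)(C)[Si](C)(C)Cl
Why: Monoalkoxide formation from the symmetric diol followed by silylation (statistical monoprotection) should give the mono-ether, which breaks the symmetry and marks the future C13 oxygen.

**Step 3**
Reactants: 5 [4-(TBSOCH2)furan-3-yl]methanol; 6 methyl 2-{[(tert-butoxycarbonyl)oxy]methyl}prop-2-enoate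
Product: 9 (5S)-3-methylidene-5-[4-(TBSOCH2)furan-3-yl]oxolan-2-one, via furan aldehyde 7 (not isolated), via hydroxy ester 8 (not isolated)
Conditions: [Ir(cod)Cl]2 (2.5 mol %), (S)-SEGPHOS (5 mol %), 4-cyano-3-nitrobenzoic acid (10 mol %), Cs2CO3 (20 mol %), THF, 70 °C
Reagents that add atoms: none
Why: In this iridium-catalysed transfer-hydrogenative 2-(alkoxycarbonyl)allylation the catalyst dehydrogenates the primary alcohol to 7, delivers the allyl fragment of 6 to one aldehyde face under control of the chiral bisphosphine to set C8 as S, and 8 lactonises in the flask.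

**Step 4**
Reactants: 9 (5S)-3-methylidene-5-[4-(TBSOCH2)furan-3-yl]oxolan-2-one
Product: 10 (3S,5S)-3-methyl-5-[4-(TBSOCH2)furan-3-yl]oxolan-2-one
Conditions: H2 (1 atm), Rh/Al2O3 (5 wt %), EtOAc, rt
Reagents that add atoms: none
Why: Heterogeneous hydrogenation of the exocyclic alkene from the face anti to the C8 furyl group should place the new C10 methyl cis to it, and rhodium on alumina is chosen because it spares the furan and the furfuryl-type C–O bond.

**Step 5**
Reactants: 10 (3S,5S)-3-methyl-5-[4-(TBSOCH2)furan-3-yl]oxolan-2-one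
Product: 12 (2S,4S)-N-methoxy-N,2-dimethyl-4-(TBSO)-4-[4-(TBSOCH2)furan-3-yl]butanamide, via hydroxy amide 11 (not isolated)
Conditions: MeNH(OMe)·HCl, AlMe3, CH2Cl2, 0 °C → rt; aq. potassium sodium tartrate; then t-BuMe2SiOTf, 2,6-lutidine, CH2Cl2, −78 → 0 °C
Reagents that add atoms: N,O-dimethylhydroxylamine hydrochloride, CNOC.Cl; tert-butyldimethylsilyl trifluoromethanesulfonate, CC(C)(C)[Si](C)(C)OS(=O)(=O)C(F)(F)F
Why: Aluminium amide aminolysis of the γ-lactone (Weinreb amide formation) followed at once by silylation of the freed C8 hydroxyl should prevent relactonisation and leave both stereocentres untouched.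

**Step 6**
Reactants: 3 1-[(4R)-2,2-dimethyl-1,3-dioxolan-4-yl]ethan-1-one; 13 ethynylmagnesium bromide; 12 (2S,4S)-N-methoxy-N,2-dimethyl-4-(TBSO)-4-[4-(TBSOCH2)furan-3-yl]butanamide
Product: 17 (2R,6S,8S)-2-[(4R)-2,2-dimethyl-1,3-dioxolan-4-yl]-2-hydroxy-6-methyl-8-(TBSO)-8-[4-(TBSOCH2)furan-3-yl]oct-3-yn-5-one, via magnesium alkoxide 14 (not isolated), via alkynylmagnesium species 15 (not isolated), via chelated adduct 16 (not isolated)
Conditions: 13 (1.0 equiv), THF, −78 °C, then 3 (1.05 equiv), −78 → −20 °C; i-PrMgCl (1.1 equiv), 0 °C → rt; 12 (0.8 equiv), 0 °C → rt; aq. NH4Cl, 0 °C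
Reagents that add atoms: none
Why: Ethynylmagnesium bromide adds to ketone 3 through a five-membered magnesium chelate between the carbonyl oxygen and the neighbouring dioxolane oxygen, alkoxide 14 is then magnesiated at the alkyne terminus to 15, and 15 attacks the amide carbonyl of 12 to give 16, which releases ynone 17 on quench, so that C3–C4 and C1–C2 are both formed with acetylene as the two-carbon linchpin. The closest known reaction types are the chelation-controlled Grignard addition to α-alkoxy ketones (Cram chelate model) and the acylation of propargylic alkoxide dianions by N-methoxy-N-methylamides (Weinreb ketone synthesis), here joined in one pot. No ring is closed in this step; the furanone ring follows in step 7 from the 4-hydroxy-2-yn-1-one formed here. The one new stereocentre, the fully substituted C4, is controlled by the (4R)-dioxolane carbon of 3: in the chelate the nucleophile enters on the face of the small hydrogen, anti to the ring CH2, which gives the C4 configuration of 30 (R by the sequence rules in 17, S once C3 is a ketone). The step needs single addition at C1 and no epimerisation at C10, and both are secured because magnesium holds the tetrahedral adduct 16 until the quench, so that no free ynone is exposed to a nucleophile or a base. It also needs the acetylide to meet the ketone before the amide, which the order of addition secures, while the furan and both silyl ethers are inert to Grignard reagents.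

**Step 7**
Reactants: 17 (2R,6S,8S)-2-[(4R)-2,2-dimethyl-1,3-dioxolan-4-yl]-2-hydroxy-6-methyl-8-(TBSO)-8-[4-(TBSOCH2)furan-3-yl]oct-3-yn-5-one
Product: 19 (2S)-2-[(4R)-2,2-dimethyl-1,3-dioxolan-4-yl]-2-methyl-5-{(2S,4S)-4-(TBSO)-4-[4-(TBSOCH2)furan-3-yl]butan-2-yl}furan-3(2H)-one, via hydroxy diketone 18 (not isolated)
Conditions: Ph3PAuNTf2 (5 mol %), toluene, H2O (0.5 equiv), rt
Reagents that add atoms: water, O
Why: Gold-catalysed Michael-type hydration of the ynone at C3 gives 18, whose tertiary C4 hydroxyl adds to the C1 carbonyl (5-exo-trig) and loses water to give the 3(2H)-furanone (cycloisomerisation of a 4-hydroxy-2-yn-1-one) under neutral conditions that should spare C10, the acetonide and the silyl ethers.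

**Step 8**
Reactants: 19 (2S)-2-[(4R)-2,2-dimethyl-1,3-dioxolan-4-yl]-2-methyl-5-{(2S,4S)-4-(TBSO)-4-[4-(TBSOCH2)furan-3-yl]butan-2-yl}furan-3(2H)-one
Product: 21 4-[(1S,3S)-1-(TBSO)-3-{(5S)-5-[(4R)-2,2-dimethyl-1,3-dioxolan-4-yl]-5-methyl-4-oxo-4,5-dihydrofuran-2-yl}butyl]-3-(TBSOCH2)furan-2(5H)-one, via furyl boronate 20 (not isolated)
Conditions: [Ir(cod)OMe]2 (2 mol %), 4,4′-di-tert-butyl-2,2′-bipyridine (4 mol %), B2pin2 (1.0 equiv), THF, 50 °C; then NaBO3·4H2O, THF/H2O, 0 °C → rt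
Reagents that add atoms: sodium perborate, [Na+].O[B-](O)(O)OO
Why: Sterically governed iridium-catalysed C–H borylation should take the furan α-position next to the small CH2OTBS group (C12) and not the one next to the branched C8 substituent, and oxidation of the C–B bond gives the 2-hydroxyfuran tautomer that settles as the conjugated butenolide with its carbonyl at C12.

**Step 9**
Reactants: 21 4-[(1S,3S)-1-(TBSO)-3-{(5S)-5-[(4R)-2,2-dimethyl-1,3-dioxolan-4-yl]-5-methyl-4-oxo-4,5-dihydrofuran-2-yl}butyl]-3-(TBSOCH2)furan-2(5H)-one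
Product: 23 (2S)-2-methyl-3-oxo-5-{(2S,4S)-4-(TBSO)-4-[5-oxo-4-(TBSOCH2)-2,5-dihydrofuran-3-yl]butan-2-yl}-2,3-dihydrofuran-2-carbaldehyde, via diol 22 (not isolated)
Conditions: H5IO6 (1.5 equiv), EtOAc, 0 °C → rt
Reagents that add atoms: none
Why: Periodic acid hydrolyses the terminal acetonide to 22 and cleaves it in the same flask (glycol cleavage), which removes the auxiliary stereocentre and leaves C5 as a non-enolisable aldehyde on the quaternary carbon.

**Step 10**
Reactants: 23 (2S)-2-methyl-3-oxo-5-{(2S,4S)-4-(TBSO)-4-[5-oxo-4-(TBSOCH2)-2,5-dihydrofuran-3-yl]butan-2-yl}-2,3-dihydrofuran-2-carbaldehyde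
Product: 25 (4S,8S,10S)-8,13-bis(TBSO)-5-hydroxy-1,4-epoxy-3-oxogermacra-1,7(11)-dien-12,6-olide (mixture at C5 and C6), via silyloxyfuran 24 (not isolated)
Conditions: i-Pr3SiOTf, Et3N, CH2Cl2, 0 °C; filtration; then syringe-pump addition to BF3·OEt2 (1.1 equiv), CH2Cl2 (0.001 M), −78 °C; aq. NaHCO3
Reagents that add atoms: none
Why: Soft enolisation of the butenolide gives 2-silyloxyfuran 24, whose γ-carbon C6 adds to the BF3-activated C5 aldehyde in a ring-closing vinylogous Mukaiyama aldol reaction under high dilution, and the two new centres at C5 and C6 need no control because both are removed in step 11.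

**Step 11**
Reactants: 25 (4S,8S,10S)-8,13-bis(TBSO)-5-hydroxy-1,4-epoxy-3-oxogermacra-1,7(11)-dien-12,6-olide
Product: 27 (4S,5E,8S,10S)-8,13-bis(TBSO)-1,4-epoxy-3-oxogermacra-1,5,7(11)-trien-12,6-olide, via mesylate 26 (not isolated)
Conditions: MeSO2Cl, Et3N, CH2Cl2, −20 °C; then DBU, −20 → 0 °C
Reagents that add atoms: none
Why: Mesylation of the C5 hydroxyl and E1cB elimination through the butenolide dienolate should form C5=C6, since the methanesulfonate is a far better leaving group than the C13 silyl ether and the bridged ten-membered ring should allow only the geometry with C4 cis to C7.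

**Step 12**
Reactants: 27 (4S,5E,8S,10S)-8,13-bis(TBSO)-1,4-epoxy-3-oxogermacra-1,5,7(11)-trien-12,6-olide
Product: 28 (4S,5E,8S,10S)-8,13-dihydroxy-1,4-epoxy-3-oxogermacra-1,5,7(11)-trien-12,6-olide
Conditions: HF·pyridine, pyridine, THF, 0 °C → rt
Reagents that add atoms: none
Why: Fluoride-mediated cleavage of both silyl ethers under buffered conditions should leave the enol lactone, the furanone and the C10 centre untouched.

**Step 13**
Reactants: 28 (4S,5E,8S,10S)-8,13-dihydroxy-1,4-epoxy-3-oxogermacra-1,5,7(11)-trien-12,6-olide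
Product: 29 (4S,5E,8S,10S)-13-acetoxy-8-hydroxy-1,4-epoxy-3-oxogermacra-1,5,7(11)-trien-12,6-olide
Conditions: Ac2O (1.05 equiv), 2,4,6-collidine, CH2Cl2, −20 °C
Reagents that add atoms: acetic anhydride, CC(=O)OC(C)=O
Why: Kinetically selective acylation of the unhindered primary allylic C13 hydroxyl over the secondary ring C8 hydroxyl is expected with one equivalent of anhydride and a hindered pyridine base at low temperature.

**Step 14**
Reactants: 29 (4S,5E,8S,10S)-13-acetoxy-8-hydroxy-1,4-epoxy-3-oxogermacra-1,5,7(11)-trien-12,6-olide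
Product: 30 (4S,5E,8S,10S)-13-acetoxy-8-(3-methylbut-2-enoyloxy)-1,4-epoxy-3-oxogermacra-1,5,7(11)-trien-12,6-olide (CNP0102620.1)
Conditions: 3-methylbut-2-enoyl chloride, pyridine, CH2Cl2, 0 °C → rt
Reagents that add atoms: 3-methylbut-2-enoyl chloride, CC(C)=CC(=O)Cl
Why: Esterification of the remaining secondary C8 hydroxyl with the acid chloride and pyridine, without a nucleophilic catalyst, should avoid displacement of the allylic C13 acetate and deconjugation of the enoyl group.

**Compound list**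

1 | methyl (4R)-2,2-dimethyl-1,3-dioxolane-4-carboxylate | COC(=O)[C@H]1COC(C)(C)O1 | starting material
2 | (4R)-N-methoxy-N,2,2-trimethyl-1,3-dioxolane-4-carboxamide | CON(C)C(=O)[C@H]1COC(C)(C)O1 | intermediate
3 | 1-[(4R)-2,2-dimethyl-1,3-dioxolan-4-yl]ethan-1-one | CC(=O)[C@H]1COC(C)(C)O1 | intermediate
4 | furan-3,4-diyldimethanol | OCc1cocc1CO | starting material
5 | [4-(TBSOCH2)furan-3-yl]methanol | OCc1cocc1CO[Si](C)(C)C(C)(C)C | intermediate
6 | methyl 2-{[(tert-butoxycarbonyl)oxy]methyl}prop-2-enoate | C=C(COC(=O)OC(C)(C)C)C(=O)OC | starting material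
7 | 4-(TBSOCH2)furan-3-carbaldehyde | O=Cc1cocc1CO[Si](C)(C)C(C)(C)C | intermediate
8 | methyl (4S)-4-hydroxy-2-methylidene-4-[4-(TBSOCH2)furan-3-yl]butanoate | COC(=O)C(=C)C[C@H](O)c1cocc1CO[Si](C)(C)C(C)(C)C | intermediate
9 | (5S)-3-methylidene-5-[4-(TBSOCH2)furan-3-yl]oxolan-2-one | O=C1O[C@H](c2cocc2CO[Si](C)(C)C(C)(C)C)CC1=C | intermediate
10 | (3S,5S)-3-methyl-5-[4-(TBSOCH2)furan-3-yl]oxolan-2-one (cis) | O=C1O[C@H](c2cocc2CO[Si](C)(C)C(C)(C)C)C[C@@H]1C | intermediate
11 | (2S,4S)-4-hydroxy-N-methoxy-N,2-dimethyl-4-[4-(TBSOCH2)furan-3-yl]butanamide | CON(C)C(=O)[C@@H](C)C[C@H](O)c1cocc1CO[Si](C)(C)C(C)(C)C | intermediate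
12 | (2S,4S)-N-methoxy-N,2-dimethyl-4-(TBSO)-4-[4-(TBSOCH2)furan-3-yl]butanamide | CON(C)C(=O)[C@@H](C)C[C@H](O[Si](C)(C)C(C)(C)C)c1cocc1CO[Si](C)(C)C(C)(C)C | intermediate
13 | ethynylmagnesium bromide | C#C[Mg]Br | starting material
14 | bromomagnesium (2R)-2-[(4R)-2,2-dimethyl-1,3-dioxolan-4-yl]but-3-yn-2-olate | C#C[C@@](C)(O[Mg]Br)[C@H]1COC(C)(C)O1 | intermediate
15 | bromomagnesium (2R)-4-(chloromagnesio)-2-[(4R)-2,2-dimethyl-1,3-dioxolan-4-yl]but-3-yn-2-olate | Cl[Mg]C#C[C@@](C)(O[Mg]Br)[C@H]1COC(C)(C)O1 | intermediate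
16 | magnesium-held tetrahedral adduct of 15 at the amide carbon of 12 | CON(C)C(O[Mg]Cl)(C#C[C@@](C)(O[Mg]Br)[C@H]1COC(C)(C)O1)[C@@H](C)C[C@H](O[Si](C)(C)C(C)(C)C)c2cocc2CO[Si](C)(C)C(C)(C)C | intermediate
17 | (2R,6S,8S)-2-[(4R)-2,2-dimethyl-1,3-dioxolan-4-yl]-2-hydroxy-6-methyl-8-(TBSO)-8-[4-(TBSOCH2)furan-3-yl]oct-3-yn-5-one | C[C@@](O)(C#CC(=O)[C@@H](C)C[C@H](O[Si](C)(C)C(C)(C)C)c1cocc1CO[Si](C)(C)C(C)(C)C)[C@H]2COC(C)(C)O2 | intermediate
18 | (2S,6S,8S)-2-[(4R)-2,2-dimethyl-1,3-dioxolan-4-yl]-2-hydroxy-6-methyl-8-(TBSO)-8-[4-(TBSOCH2)furan-3-yl]octane-3,5-dione | C[C@@](O)(C(=O)CC(=O)[C@@H](C)C[C@H](O[Si](C)(C)C(C)(C)C)c1cocc1CO[Si](C)(C)C(C)(C)C)[C@H]2COC(C)(C)O2 | intermediate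
19 | (2S)-2-[(4R)-2,2-dimethyl-1,3-dioxolan-4-yl]-2-methyl-5-{(2S,4S)-4-(TBSO)-4-[4-(TBSOCH2)furan-3-yl]butan-2-yl}furan-3(2H)-one | CC1(C)OC[C@@H](O1)[C@]2(C)OC(=CC2=O)[C@@H](C)C[C@H](O[Si](C)(C)C(C)(C)C)c3cocc3CO[Si](C)(C)C(C)(C)C | intermediate
20 | 19 carrying a pinacolboryl group on the furan α-carbon next to the CH2OTBS group (C12) | CC1(C)OC[C@@H](O1)[C@]2(C)OC(=CC2=O)[C@@H](C)C[C@H](O[Si](C)(C)C(C)(C)C)c3coc(B4OC(C)(C)C(C)(C)O4)c3CO[Si](C)(C)C(C)(C)C | intermediate
21 | 4-[(1S,3S)-1-(TBSO)-3-{(5S)-5-[(4R)-2,2-dimethyl-1,3-dioxolan-4-yl]-5-methyl-4-oxo-4,5-dihydrofuran-2-yl}butyl]-3-(TBSOCH2)furan-2(5H)-one | CC1(C)OC[C@@H](O1)[C@]2(C)OC(=CC2=O)[C@@H](C)C[C@H](O[Si](C)(C)C(C)(C)C)C3=C(CO[Si](C)(C)C(C)(C)C)C(=O)OC3 | intermediate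
22 | 21 with the dioxolane opened to the (1R)-1,2-dihydroxyethyl group | OC[C@@H](O)[C@]1(C)OC(=CC1=O)[C@@H](C)C[C@H](O[Si](C)(C)C(C)(C)C)C2=C(CO[Si](C)(C)C(C)(C)C)C(=O)OC2 | intermediate
23 | (2S)-2-methyl-3-oxo-5-{(2S,4S)-4-(TBSO)-4-[5-oxo-4-(TBSOCH2)-2,5-dihydrofuran-3-yl]butan-2-yl}-2,3-dihydrofuran-2-carbaldehyde | O=C[C@]1(C)OC(=CC1=O)[C@@H](C)C[C@H](O[Si](C)(C)C(C)(C)C)C2=C(CO[Si](C)(C)C(C)(C)C)C(=O)OC2 | intermediate
24 | 23 with the butenolide as its 2-(triisopropylsilyloxy)furan | O=C[C@]1(C)OC(=CC1=O)[C@@H](C)C[C@H](O[Si](C)(C)C(C)(C)C)c2coc(O[Si](C(C)C)(C(C)C)C(C)C)c2CO[Si](C)(C)C(C)(C)C | intermediate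
25 | (4S,8S,10S)-8,13-bis(TBSO)-5-hydroxy-1,4-epoxy-3-oxogermacra-1,7(11)-dien-12,6-olide (mixture at C5 and C6) | CC(C)(C)[Si](C)(C)OCC1=C2C(OC1=O)C(O)[C@]3(C)OC(=CC3=O)[C@@H](C)C[C@@H]2O[Si](C)(C)C(C)(C)C | intermediate
26 | C5 methanesulfonate of 25 | CC(C)(C)[Si](C)(C)OCC1=C2C(OC1=O)C(OS(C)(=O)=O)[C@]3(C)OC(=CC3=O)[C@@H](C)C[C@@H]2O[Si](C)(C)C(C)(C)C | intermediate
27 | (4S,5E,8S,10S)-8,13-bis(TBSO)-1,4-epoxy-3-oxogermacra-1,5,7(11)-trien-12,6-olide | CC(C)(C)[Si](C)(C)OCC1=C2/C(=C\[C@]3(C)OC(=CC3=O)[C@@H](C)C[C@@H]2O[Si](C)(C)C(C)(C)C)OC1=O | intermediate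
28 | (4S,5E,8S,10S)-8,13-dihydroxy-1,4-epoxy-3-oxogermacra-1,5,7(11)-trien-12,6-olide | OCC1=C2/C(=C\[C@]3(C)OC(=CC3=O)[C@@H](C)C[C@@H]2O)OC1=O | intermediate
29 | (4S,5E,8S,10S)-13-acetoxy-8-hydroxy-1,4-epoxy-3-oxogermacra-1,5,7(11)-trien-12,6-olide | CC(=O)OCC1=C2/C(=C\[C@]3(C)OC(=CC3=O)[C@@H](C)C[C@@H]2O)OC1=O | intermediate
30 | (4S,5E,8S,10S)-13-acetoxy-8-(3-methylbut-2-enoyloxy)-1,4-epoxy-3-oxogermacra-1,5,7(11)-trien-12,6-olide (CNP0102620.1) | CC(=O)OCC1=C2/C(=C\[C@]3(C)OC(=CC3=O)[C@@H](C)C[C@@H]2OC(=O)C=C(C)C)OC1=O | target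

**Totals**

Total step count: 14. Longest linear sequence: 13 steps (4 → 30, steps 2–14).

**Steps most likely to fail**

Step 10. The medium-ring closure may lose to intermolecular aldol addition (oligomerisation), and the Lewis acid may ionise the allylic C13 silyl ether of the silyloxyfuran. The fallback closes the ring by olefination instead of aldol addition and sets out from 21. Soft enolisation (i-Pr3SiOTf, Et3N) would give the silyloxyfuran F1, which N-bromosuccinimide at −78 °C would brominate at C6 to the γ-bromobutenolide F2. An Arbuzov reaction with P(OEt)3 would give the γ-phosphonate F3, and periodic acid as in step 9 would give the phosphonate aldehyde F4. Intramolecular Horner–Wadsworth–Emmons olefination (LiCl, i-Pr2NEt, MeCN, high dilution) would then close the ring and form C5=C6 in one operation, coming back to the route at 27.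

Step 6. Incomplete chelation would erode facial selectivity at C4, and slow acylation of the hindered dimagnesium species could stall the one-pot sequence. The fallback builds the furanone by an aldol/1,3-diketone cyclodehydration route and sets out from 3 and 12. 1-Ethoxyvinyllithium precomplexed with MgBr2·OEt2 would add to 3 under the same chelation control to give the enol ether F5, where C4 epimers could be separated. Mild aqueous acid would give the hydroxy ketone F6, and Me3SiCl with imidazole the silyl ether F7. Amide 12 would be reduced with i-Bu2AlH to the aldehyde F8. The lithium enolate of F7 (LiN(i-Pr)2, THF, −78 °C) would add to F8 to give the aldol F9, and Dess–Martin periodinane would give the diketone F10. Pyridinium p-toluenesulfonate in wet CH2Cl2 would remove the silyl group and cyclodehydrate through 18, coming back to the route at 19.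

Step 8. The C–H borylation may discriminate poorly between the two furan α-positions. The fallback replaces steric control by a hydroxyl-directed C–H silylation and sets out from 19. Selective cleavage of the primary silyl ether (HF·pyridine, 0 °C) would give the alcohol F11, and Et2SiH2 with [Ir(cod)OMe]2 would give the hydrosilyl ether F12. With [Ir(cod)OMe]2, 3,4,7,8-tetramethyl-1,10-phenanthroline and norbornene as hydrogen acceptor, F12 should silylate only the adjacent α-C–H (C12) to give the oxasilole F13. Tamao–Fleming oxidation (H2O2, KHCO3, KF) would give the hydroxymethyl butenolide F14, and t-BuMe2SiCl with imidazole would come back to the route at 21.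

**Further compounds**

F1 | step 10 | 2-(triisopropylsilyloxy)furan form of 21 | CC1(C)OC[C@@H](O1)[C@]2(C)OC(=CC2=O)[C@@H](C)C[C@H](O[Si](C)(C)C(C)(C)C)c3coc(O[Si](C(C)C)(C(C)C)C(C)C)c3CO[Si](C)(C)C(C)(C)C
F2 | step 10 | 21 brominated at the butenolide γ-carbon C6 | CC1(C)OC[C@@H](O1)[C@]2(C)OC(=CC2=O)[C@@H](C)C[C@H](O[Si](C)(C)C(C)(C)C)C3=C(CO[Si](C)(C)C(C)(C)C)C(=O)OC3Br
F3 | step 10 | 21 carrying a diethoxyphosphoryl group at C6 | CC1(C)OC[C@@H](O1)[C@]2(C)OC(=CC2=O)[C@@H](C)C[C@H](O[Si](C)(C)C(C)(C)C)C3=C(CO[Si](C)(C)C(C)(C)C)C(=O)OC3P(=O)(OCC)OCC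
F4 | step 10 | 23 carrying a diethoxyphosphoryl group at C6 | O=C[C@]1(C)OC(=CC1=O)[C@@H](C)C[C@H](O[Si](C)(C)C(C)(C)C)C2=C(CO[Si](C)(C)C(C)(C)C)C(=O)OC2P(=O)(OCC)OCC
F5 | step 6 | (2S)-2-[(4R)-2,2-dimethyl-1,3-dioxolan-4-yl]-3-ethoxybut-3-en-2-ol | CCOC(=C)[C@@](C)(O)[C@H]1COC(C)(C)O1
F6 | step 6 | (3S)-3-[(4R)-2,2-dimethyl-1,3-dioxolan-4-yl]-3-hydroxybutan-2-one | CC(=O)[C@@](C)(O)[C@H]1COC(C)(C)O1
F7 | step 6 | trimethylsilyl ether of F6 | CC(=O)[C@@](C)(O[Si](C)(C)C)[C@H]1COC(C)(C)O1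
F8 | step 6 | (2S,4S)-2-methyl-4-(TBSO)-4-[4-(TBSOCH2)furan-3-yl]butanal | O=C[C@@H](C)C[C@H](O[Si](C)(C)C(C)(C)C)c1cocc1CO[Si](C)(C)C(C)(C)C
F9 | step 6 | aldol of F7 and F8 (C1 carbinol, mixture) | C[C@@](O[Si](C)(C)C)(C(=O)CC(O)[C@@H](C)C[C@H](O[Si](C)(C)C(C)(C)C)c1cocc1CO[Si](C)(C)C(C)(C)C)[C@H]2COC(C)(C)O2
F10 | step 6 | trimethylsilyl ether of 18 | C[C@@](O[Si](C)(C)C)(C(=O)CC(=O)[C@@H](C)C[C@H](O[Si](C)(C)C(C)(C)C)c1cocc1CO[Si](C)(C)C(C)(C)C)[C@H]2COC(C)(C)O2
F11 | step 8 | 19 with the primary silyl ether cleaved (free C13 hydroxyl) | CC1(C)OC[C@@H](O1)[C@]2(C)OC(=CC2=O)[C@@H](C)C[C@H](O[Si](C)(C)C(C)(C)C)c3cocc3CO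
F12 | step 8 | diethyl(hydrido)silyl ether of F11 | CC1(C)OC[C@@H](O1)[C@]2(C)OC(=CC2=O)[C@@H](C)C[C@H](O[Si](C)(C)C(C)(C)C)c3cocc3CO[SiH](CC)CC
F13 | step 8 | oxasilole formed by C–H silylation of F12 at the adjacent furan α-carbon (C12) | CC1(C)OC[C@@H](O1)[C@]2(C)OC(=CC2=O)[C@@H](C)C[C@H](O[Si](C)(C)C(C)(C)C)c3coc4c3CO[Si]4(CC)CC
F14 | step 8 | 21 with a free C13 hydroxyl | CC1(C)OC[C@@H](O1)[C@]2(C)OC(=CC2=O)[C@@H](C)C[C@H](O[Si](C)(C)C(C)(C)C)C3=C(CO)C(=O)OC3
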